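**Retrosynthetic overview**

1. C4–O bond, made last: axial hydride delivery to a flavanone gives the 2,4-cis carbinol, so the trans carbinol is made by C–O bond formation instead. O5–H of ring A is ortho (through C4a) to C4, so the O5 phenoxide can expel a C4 acetate to give the planar ortho-quinone methide C5(=O)–C4a=C4; water then adds to C4 on the face away from the C2 aryl group. Both C4 epimers of the precursor converge on (4R), and all three hydroxyls are freed in base, never in acid.
2. C8–C1″ (prenyl) bond and free O5–H: tandem Claisen (O5→C6) / Cope (C6→C8) shift of an O5-prenyl ether on the intact (S)-flavanone. Until then the prenyl group serves as the O5 protecting group.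
3. C2–C1′ bond and the C2 stereocentre: Pd/pyridine-oxazoline asymmetric conjugate arylation of 7-methoxy-5-prenyloxychromone with (4-acetoxyphenyl)boronic acid.
4. Ring order: ring A is bought (symmetric 2′,6′-dihydroxy-4′-methoxyacetophenone), ring C is closed by enaminone cyclisation (O1–C2), ring B is attached in step 3.

Key step: step 7

Remark: the target SMILES is read as (2S,4R), i.e. the C2 aryl group and the C4 hydroxyl are trans on ring C; prenyl = 3-methylbut-2-enyl.
Remark: (R)-t-BuPyOx is assumed to give the 2S product in step 3, by analogy with the sense of induction of this catalyst family on cyclic enones; if the sense proves opposite, the antipodal ligand is used.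

**Route**

Step 1
Reactants: 1 1-(2,6-dihydroxy-4-methoxyphenyl)ethanone; 2 1-bromo-3-methylbut-2-ene (prenyl bromide)
Product: 3 1-[2-hydroxy-4-methoxy-6-(3-methylbut-2-enyloxy)phenyl]ethanone
Conditions: prenyl bromide (1.05 equiv), K2CO3, acetone, 56 °C
Reagents that add atoms: prenyl bromide, CC(C)=CCBr
Why: Williamson etherification in which the two hydroxyls of 1 are equivalent by symmetry and the remaining one is then held in a strong hydrogen bond to the acetyl carbonyl, so mono-O-prenylation should be clean and no C-prenylation regiochemistry has to be solved.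

Step 2
Reactants: 3 1-[2-hydroxy-4-methoxy-6-(3-methylbut-2-enyloxy)phenyl]ethanone; 4 N,N-dimethylformamide dimethyl acetal
Product: 6 7-methoxy-5-(3-methylbut-2-enyloxy)-4H-chromen-4-one, via enaminone 5 (not isolated)
Conditions: DMF-DMA, toluene, 95 °C; then AcOH, 60 °C
Reagents that add atoms: N,N-dimethylformamide dimethyl acetal, COC(OC)N(C)C
Why: Enaminone formation from the methyl ketone followed by addition of the chelated 2′-OH to the β-carbon and loss of dimethylamine (6-endo-trig addition–elimination) is the standard chromone synthesis and should close ring C without touching the aryl prenyl ether.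

Step 3
Reactants: 6 7-methoxy-5-(3-methylbut-2-enyloxy)-4H-chromen-4-one; 7 (4-acetoxyphenyl)boronic acid
Product: 8 (2S)-2-(4-acetoxyphenyl)-7-methoxy-5-(3-methylbut-2-enyloxy)chroman-4-one
Conditions: Pd(OCOCF3)2 (5 mol%), (R)-t-BuPyOx (6 mol%), NH4PF6 (30 mol%), H2O (5 equiv), ClCH2CH2Cl, 60 °C
Reagents that add atoms: (4-acetoxyphenyl)boronic acid, CC(=O)Oc1ccc(cc1)B(O)O
Why: Catalytic asymmetric conjugate addition of an arylboronic acid to a chromone under cationic Pd(II)/pyridine-oxazoline catalysis, in which the aryl–Pd species adds to C2 on the enone face left open by the tert-butyl group of the ligand (setting C2 as S) and the Pd enolate is protonated by water under non-basic conditions, so the flavanone should not ring-open and the acetate and prenyl ether should survive.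

Step 4
Reactants: 8 (2S)-2-(4-acetoxyphenyl)-7-methoxy-5-(3-methylbut-2-enyloxy)chroman-4-one
Product: 11 (2S)-2-(4-acetoxyphenyl)-5-hydroxy-7-methoxy-8-(3-methylbut-2-enyl)chroman-4-one, via C6 reverse-prenyl ortho-dienone 9 (not isolated), via C8-prenyl para-dienone 10 (not isolated)
Conditions: Eu(fod)3 (10 mol%), CHCl3, 65 °C, sealed tube
Reagents that add atoms: none
Why: Lewis-acid-catalysed aromatic Claisen rearrangement followed by a Cope rearrangement (para-Claisen–Cope, a known reaction of 5-O-prenyl flavanones), in which Eu(III) chelated by O5 and the C4 carbonyl promotes the [3,3] shift to C6, the crowded dienone 9 relays the allyl unit by a second [3,3] shift to C8 (the only position para to O5, with O1 already locked in ring C), and enolisation of 10 should give the 5-hydroxy-8-prenyl pattern with C2 untouched in the neutral aprotic medium.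

Step 5
Reactants: 11 (2S)-2-(4-acetoxyphenyl)-5-hydroxy-7-methoxy-8-(3-methylbut-2-enyl)chroman-4-one
Product: 12 (2S,4S)-2-(4-acetoxyphenyl)-7-methoxy-8-(3-methylbut-2-enyl)chromane-4,5-diol
Conditions: NaBH4, CeCl3·7H2O, MeOH/THF, −40 → −10 °C; pH 7 buffer
Reagents that add atoms: none
Why: Luche-type borohydride reduction of the chelated aryl ketone at low temperature, where the aryl acetate should survive (any loss is made good in step 6) and axial hydride delivery should give mainly the 2,4-cis carbinol, whose C4 configuration is irrelevant because step 7 erases it.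

Step 6
Reactants: 12 (2S,4S)-2-(4-acetoxyphenyl)-7-methoxy-8-(3-methylbut-2-enyl)chromane-4,5-diol
Product: 13 (2S,4S)-2-(4-acetoxyphenyl)-7-methoxy-8-(3-methylbut-2-enyl)chromane-4,5-diyl diacetate
Conditions: Ac2O, pyridine, DMAP (cat.), CH2Cl2, 0 °C → rt
Reagents that add atoms: acetic anhydride, CC(=O)OC(C)=O
Why: DMAP-catalysed acylation of the O5 phenol and the C4 benzylic alcohol under basic conditions that cannot ionise C4 should install the leaving group at C4 and the base-labile trigger on O5.

Step 7
Reactants: 13 (2S,4S)-2-(4-acetoxyphenyl)-7-methoxy-8-(3-methylbut-2-enyl)chromane-4,5-diyl diacetate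
Product: 15 (2S,4R)-2-(4-hydroxyphenyl)-7-methoxy-8-(3-methylbut-2-enyl)chromane-4,5-diol (target), via ortho-quinone methide 14 (not isolated)
Conditions: LiOH, THF/H2O (1:1, ca. 5 mM), 0 °C; then pH 7 phosphate buffer
Reagents that add atoms: water, O
Why: Hydroxide should cleave the two aryl acetates first, after which the O5 phenoxide expels the C4 acetate across C5–C4a–C4 (1,4-elimination) to give ortho-quinone methide 14, in which C4 is trigonal and the configuration from step 5 is erased; water then adds to C4 and re-aromatises ring A. The closest known reaction types are the base-triggered generation of ortho-quinone methides from 2-acetoxybenzyl acetates with capture by water or alcohols, and the trans-selective capture of flavan-4-yl cations by nucleophiles. No ring is closed. The new C4 stereocentre is set under substrate control by C2: ring C of 14 is a sofa with C2 out of plane and the C2 aryl pseudo-equatorial, and water should attack C4 along the axial trajectory staggered to the C3 substituents and anti to the axial C3–H bond, i.e. on the face opposite to the aryl group, which gives the 2,4-trans (4R) carbinol, whereas attack on the other face eclipses that C3–H bond. The step needs quinone methide formation to outrun direct acyl–oxygen hydrolysis of the C4 acetate, which the much faster cleavage of aryl acetates and the donor oxygens O1 and O7 on ring A should secure, and it needs water addition to outrun tautomerisation to the flav-3-ene, which the ring secures by holding C3 anti to O5 (no intramolecular 1,5-hydrogen shift) together with the dilute water-rich medium at 0 °C. Any cis carbinol that forms can be re-acetylated and resubmitted, since both epimers give the same 14.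

**Compound list**

1 | 1-(2,6-dihydroxy-4-methoxyphenyl)ethanone | CC(=O)c1c(O)cc(OC)cc1O | starting material
2 | 1-bromo-3-methylbut-2-ene (prenyl bromide) | CC(C)=CCBr | starting material
3 | 1-[2-hydroxy-4-methoxy-6-(3-methylbut-2-enyloxy)phenyl]ethanone | CC(=O)c1c(O)cc(OC)cc1OCC=C(C)C | intermediate
4 | N,N-dimethylformamide dimethyl acetal | COC(OC)N(C)C | starting material
5 | (E)-3-(dimethylamino)-1-[2-hydroxy-4-methoxy-6-(3-methylbut-2-enyloxy)phenyl]prop-2-en-1-one | CN(C)/C=C/C(=O)c1c(O)cc(OC)cc1OCC=C(C)C | intermediate
6 | 7-methoxy-5-(3-methylbut-2-enyloxy)-4H-chromen-4-one | O=c1ccoc2cc(OC)cc(OCC=C(C)C)c12 | intermediate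
7 | (4-acetoxyphenyl)boronic acid | CC(=O)Oc1ccc(cc1)B(O)O | starting material
8 | (2S)-2-(4-acetoxyphenyl)-7-methoxy-5-(3-methylbut-2-enyloxy)chroman-4-one | COc1cc(OCC=C(C)C)c2c(c1)O[C@H](c1ccc(OC(C)=O)cc1)CC2=O | intermediate
9 | (2S)-2-(4-acetoxyphenyl)-7-methoxy-6-(2-methylbut-3-en-2-yl)-2,3-dihydro-4H-chromene-4,5(6H)-dione (ortho-dienone; C6 epimers) | COC1=CC2=C(C(=O)C1C(C)(C)C=C)C(=O)C[C@@H](c1ccc(OC(C)=O)cc1)O2 | intermediate
10 | (2S)-2-(4-acetoxyphenyl)-7-methoxy-8-(3-methylbut-2-enyl)-2,3-dihydro-4H-chromene-4,5(8H)-dione (para-dienone; C8 epimers) | COC1=CC(=O)C2=C(C1CC=C(C)C)O[C@H](c1ccc(OC(C)=O)cc1)CC2=O | intermediate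
11 | (2S)-2-(4-acetoxyphenyl)-5-hydroxy-7-methoxy-8-(3-methylbut-2-enyl)chroman-4-one | COc1cc(O)c2c(c1CC=C(C)C)O[C@H](c1ccc(OC(C)=O)cc1)CC2=O | intermediate
12 | (2S,4S)-2-(4-acetoxyphenyl)-7-methoxy-8-(3-methylbut-2-enyl)chromane-4,5-diol (2,4-cis) | COc1cc(O)c2c(c1CC=C(C)C)O[C@H](c1ccc(OC(C)=O)cc1)C[C@@H]2O | intermediate
13 | (2S,4S)-2-(4-acetoxyphenyl)-7-methoxy-8-(3-methylbut-2-enyl)chromane-4,5-diyl diacetate | COc1cc(OC(C)=O)c2c(c1CC=C(C)C)O[C@H](c1ccc(OC(C)=O)cc1)C[C@@H]2OC(C)=O | intermediate
14 | (2S)-2-(4-hydroxyphenyl)-7-methoxy-8-(3-methylbut-2-enyl)-2,3-dihydro-5H-chromen-5-one (ortho-quinone methide) | COC1=CC(=O)C2=CC[C@@H](c3ccc(O)cc3)OC2=C1CC=C(C)C | intermediate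
15 | (2S,4R)-2-(4-hydroxyphenyl)-7-methoxy-8-(3-methylbut-2-enyl)chromane-4,5-diol (4,5,4'-trihydroxy-7-methoxy-8-prenylflavan) | COc1cc(O)c2c(c1CC=C(C)C)O[C@H](c1ccc(O)cc1)C[C@H]2O | target

**Step count and risks**

Total steps: 7. Longest linear sequence: 7 steps (from 1).

Steps most likely to fail:

1. Step 7 (key step). Three processes could go wrong. The trans:cis ratio may be eroded by direct saponification of the C4 acetate with retention or by water adding to the less favoured face of the quinone methide. Base may remove a C3 proton from 14 and give the flav-3-ene. Phenoxides of product may capture 14 instead of water and give oligomers. The fallback is a stereospecific SN2 inversion with O5 masked; it sets out from 11 and comes back at 15. Silylation of O5 (TBSOTf, 2,6-lutidine, CH2Cl2) gives the 5-O-silyl flavanone F1. Luche reduction gives the 2,4-cis alcohol F2. A Mitsunobu reaction with benzoic acid (PPh3, DIAD, toluene, 0 °C) inverts C4 to the 2,4-trans benzoate F3. DIBAL-H (CH2Cl2, −78 °C) removes the benzoate and the aryl acetate reductively while O5 stays silylated, giving the trans diol F4. Buffered TBAF/AcOH (THF, 0 °C) then frees O5 to give 15.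

2. Step 3. Insertion of the electron-rich 5,7-dioxygenated chromone into the aryl–Pd bond may be slow, so that protodeboronation of 7 wins. Facial discrimination may be insufficient. Adventitious Pd(0) may cleave the prenyl ether. The fallback replaces enantioselective C–C bond formation by ring closure of a chalcone and kinetic resolution; it sets out from 3 and comes back at 8. Claisen–Schmidt condensation of 3 with 4-hydroxybenzaldehyde (KOH, EtOH) gives the chalcone F5. Oxa-Michael cyclisation (NaOAc, EtOH, reflux) gives the racemic 4′-hydroxyflavanone F6. Acetylation (Ac2O, pyridine) gives the racemic flavanone acetate F7. Ru–TsDPEN transfer hydrogenation (HCO2H/Et3N), with the catalyst antipode matched to the 2R enantiomer, reduces that enantiomer to the 2,4-cis alcohol F8 and leaves (S)-flavanone 8, which is separated and enters step 4.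

3. Step 4. Dienone 9 may enolise before the Cope shift and stop at the 6-(2-methylbut-3-en-2-yl) phenol. A formal [1,3] shift may give the 6-prenyl isomer. The Lewis acid may open ring C and erode C2. The fallback moves the sigmatropic sequence to the achiral chromone, where no stereocentre can be lost and purely thermal activation is allowed; it sets out from 6 and comes back at 11. Heating 6 in N,N-diethylaniline at 190 °C gives the 5-hydroxy-8-prenylchromone F9. Its asymmetric conjugate arylation with 7 under the conditions of step 3 gives 11 directly.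

Further compounds
F1 | step 7 | (2S)-2-(4-acetoxyphenyl)-5-(tert-butyldimethylsilyloxy)-7-methoxy-8-(3-methylbut-2-enyl)chroman-4-one | COc1cc(O[Si](C)(C)C(C)(C)C)c2c(c1CC=C(C)C)O[C@H](c1ccc(OC(C)=O)cc1)CC2=O
F2 | step 7 | (2S,4S)-2-(4-acetoxyphenyl)-5-(tert-butyldimethylsilyloxy)-7-methoxy-8-(3-methylbut-2-enyl)chroman-4-ol | COc1cc(O[Si](C)(C)C(C)(C)C)c2c(c1CC=C(C)C)O[C@H](c1ccc(OC(C)=O)cc1)C[C@@H]2O
F3 | step 7 | (2S,4R)-2-(4-acetoxyphenyl)-5-(tert-butyldimethylsilyloxy)-7-methoxy-8-(3-methylbut-2-enyl)chroman-4-yl benzoate | COc1cc(O[Si](C)(C)C(C)(C)C)c2c(c1CC=C(C)C)O[C@H](c1ccc(OC(C)=O)cc1)C[C@H]2OC(=O)c1ccccc1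
F4 | step 7 | (2S,4R)-5-(tert-butyldimethylsilyloxy)-2-(4-hydroxyphenyl)-7-methoxy-8-(3-methylbut-2-enyl)chroman-4-ol | COc1cc(O[Si](C)(C)C(C)(C)C)c2c(c1CC=C(C)C)O[C@H](c1ccc(O)cc1)C[C@H]2O
F5 | step 3 | (E)-1-[2-hydroxy-4-methoxy-6-(3-methylbut-2-enyloxy)phenyl]-3-(4-hydroxyphenyl)prop-2-en-1-one | COc1cc(O)c(C(=O)/C=C/c2ccc(O)cc2)c(OCC=C(C)C)c1
F6 | step 3 | racemic 2-(4-hydroxyphenyl)-7-methoxy-5-(3-methylbut-2-enyloxy)chroman-4-one | COc1cc(OCC=C(C)C)c2c(c1)OC(c1ccc(O)cc1)CC2=O
F7 | step 3 | racemic 2-(4-acetoxyphenyl)-7-methoxy-5-(3-methylbut-2-enyloxy)chroman-4-one | COc1cc(OCC=C(C)C)c2c(c1)OC(c1ccc(OC(C)=O)cc1)CC2=O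
F8 | step 3 | (2R,4R)-2-(4-acetoxyphenyl)-7-methoxy-5-(3-methylbut-2-enyloxy)chroman-4-ol | COc1cc(OCC=C(C)C)c2c(c1)O[C@@H](c1ccc(OC(C)=O)cc1)C[C@H]2O
F9 | step 4 | 5-hydroxy-7-methoxy-8-(3-methylbut-2-enyl)-4H-chromen-4-one | O=c1ccoc2c(CC=C(C)C)c(OC)cc(O)c12
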